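The dihydropyranone is treated as a cyclised, dehydrated δ-hydroxy-β-diketone, and the 3-acylcoumarin as the Knoevenagel–translactonisation product of a salicylaldehyde (masked as a lactol) with a 4-hydroxy-2-pyrone. Everything rests on the acetate unit C-3/C-4 of the pyranone ring, flanked by the oxygen-bearing C-2 and the methine C-5: as ketene it is nucleophilic at C-3 and electrophilic at C-4. In one flask, acetyl chloride, acetaldehyde and a dioxinone dienolate are joined; a catalytic asymmetric [2+2] sets C-2 and forms C-2–C-3, and acylative opening of the transient β-lactone forms C-4–C-5. The side-chain stereocentres are bought with (2R,3R)-2,3-epoxybutane.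

Key step: step 4

Assumption: O-trimethylsilylquinine is taken as the pseudoenantiomer that delivers the (S)-lactone; should the sense of induction be opposite, O-trimethylsilylquinidine is used in its place. Compounds 1 and 2 are taken as catalogue compounds.

Step 1
Reactants: 1 1-bromo-3,5-dimethoxy-2-methylbenzene, 2 (2R,3R)-2,3-dimethyloxirane
Product: 4 (2R,3R)-3-(3,5-dimethoxy-2-methylphenyl)butan-2-ol, via arylmagnesium bromide 3 (not isolated)
Conditions: Mg, THF, 50 °C; then CuI (10 mol%), 2 (1.5 equiv), −30 °C → rt; aq. NH4Cl
Reagents that add atoms: none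
Why: Copper-catalysed SN2 opening of the epoxide by the aryl Grignard reagent: the two carbons of the C2-symmetric trans-epoxide are equivalent, attack is anti, so the attacked carbon is inverted to the (R)-benzylic centre and the untouched carbinol carbon stays (R), both stereocentres coming from purchased 2.

Step 2
Reactants: 4 (2R,3R)-3-(3,5-dimethoxy-2-methylphenyl)butan-2-ol
Product: 5 (3R,4R)-1,6,8-trimethoxy-3,4,5-trimethyl-3,4-dihydro-1H-isochromene (both C-1 epimers)
Conditions: HC(OMe)3 (5 equiv), Me3SiOTf (10 mol%), CH2Cl2, −20 → 0 °C; Et3N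
Reagents that add atoms: trimethyl orthoformate, COC(OC)OC
Why: Oxa-Pictet–Spengler cyclisation with the orthoester as formyl equivalent: the alcohol exchanges into the orthoformate, ionisation gives a dialkoxycarbenium ion, and the only free ortho carbon (para to one methoxy group, ortho to the other) closes the pyran ring, which places the future C-4 of the coumarin; the acetal centre is uncontrolled and is lost later.

Step 3
Reactants: 5 (3R,4R)-1,6,8-trimethoxy-3,4,5-trimethyl-3,4-dihydro-1H-isochromene
Product: 6 (3R,4R)-3,4,5-trimethyl-3,4-dihydro-1H-isochromene-1,6,8-triol (lactol, ring tautomer of 4,6-dihydroxy-2-[(2R,3R)-3-hydroxybutan-2-yl]-3-methylbenzaldehyde)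
Conditions: BBr3 (5 equiv), CH2Cl2, −78 → 0 °C; then H2O, 0 °C
Reagents that add atoms: water, O
Why: Lewis-acid ether cleavage: both aryl methyl ethers are cleaved and the methyl acetal is ionised and hydrolysed to the lactol, while the two stereocentres are untouched because the secondary C–O bond stays intact.

Step 4
Reactants: 7 acetyl chloride, 8 acetaldehyde, 9 2,2,6-trimethyl-4H-1,3-dioxin-4-one
Product: 13 6-[(4S)-4-hydroxy-2-oxopentyl]-2,2-dimethyl-4H-1,3-dioxin-4-one, via ketene 10 (not isolated), via (S)-4-methyloxetan-2-one 11 (not isolated), via lithium dienolate 12 (not isolated)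
Conditions: 7 (1.5 equiv), 8 (1.0 equiv), iPr2NEt, O-trimethylsilylquinine (10 mol%), LiClO4, CH2Cl2/Et2O, −78 °C; then transfer by cannula into 12 [from 9 (4 equiv), LiN(SiMe3)2, THF, −78 °C], −78 → −40 °C; aq. NH4Cl
Reagents that add atoms: none
Why: Acetyl chloride is dehydrohalogenated to ketene 10, which the alkaloid turns into a chiral ammonium enolate; this adds through its CH2 carbon to LiClO4-activated acetaldehyde (bond C-3–C-2 of the later pyranone), and the aldolate closes 4-exo-trig onto the acylammonium carbon to release lactone 11 and the catalyst. The hard lithium dienolate 12 then attacks the strained lactone carbonyl through its γ-carbon and cleaves the acyl–oxygen bond (bond C-4–C-5), leaving the δ-alkoxide of the keto-dioxinone. The closest known reaction types are the catalytic asymmetric acyl halide–aldehyde cyclocondensation (ketene–aldehyde [2+2]) and the Claisen-type acylation of lithium ester enolates by β-lactones, run here in one flask. No ring of the target closes in this step; the oxetanone is a temporary ring that is opened again. The single new stereocentre, the carbinol carbon that becomes C-2 of the pyranone, is set by the catalyst in the aldol event and is not touched by the ring opening. The step needs acyl–oxygen and not alkyl–oxygen cleavage (hard lithium enolate at low temperature, secondary β-carbon), γ- and not α-acylation (the extended lithium dienolate takes acyl donors at its terminus) and monoaddition (the product is deprotonated to a stabilised enolate, hence the excess of 12, which also absorbs the ammonium salt).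

Step 5
Reactants: 13 6-[(4S)-4-hydroxy-2-oxopentyl]-2,2-dimethyl-4H-1,3-dioxin-4-one
Product: 15 4-hydroxy-6-[(2S)-2-hydroxypropyl]-2H-pyran-2-one, via acylketene 14 (not isolated)
Conditions: PhMe (0.01 M), 110 °C, 1 h
Reagents that add atoms: none
Why: Dioxinone thermolysis: retro-[4+2] expels acetone and the acylketene is trapped by the enol oxygen of its own δ-ketone in a six-membered cyclisation to the 4-hydroxy-2-pyrone; the neutral medium leaves the β-hydroxy ketone and its stereocentre untouched.

Step 6
Reactants: 6 (3R,4R)-3,4,5-trimethyl-3,4-dihydro-1H-isochromene-1,6,8-triol, 15 4-hydroxy-6-[(2S)-2-hydroxypropyl]-2H-pyran-2-one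
Product: 17 7-hydroxy-5-[(2R,3R)-3-hydroxybutan-2-yl]-6-methyl-3-[(2S)-2-methyl-4-oxo-3,4-dihydro-2H-pyran-6-yl]-2H-chromen-2-one (CNP0270207.1), via ring-opened coumarin diketone 16 (not isolated)
Conditions: piperidine (20 mol%), AcOH (20 mol%), EtOH, 60 °C; then TsOH·H2O (0.3 equiv), rt
Reagents that add atoms: none
Why: Knoevenagel condensation of the hydroxy-aldehyde tautomer of 6 with C-3 of the hydroxypyrone, then attack of the ortho phenol on the pyrone carbonyl with ring opening (translactonisation) to coumarin 16, then acid-catalysed hemiketalisation of the δ-hydroxyl onto the coumarin-bound ketone and dehydration to the vinylogous ester; no stereocentre is formed or touched, and the aromatic coumarin should act as the sink that drains the lactol and any C-1 adduct.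

Compound list
1 | 1-bromo-3,5-dimethoxy-2-methylbenzene | COc1cc(OC)c(C)c(Br)c1 | starting material
2 | (2R,3R)-2,3-dimethyloxirane | C[C@H]1O[C@@H]1C | starting material
3 | (3,5-dimethoxy-2-methylphenyl)magnesium bromide | COc1cc(OC)c(C)c([Mg]Br)c1 | intermediate
4 | (2R,3R)-3-(3,5-dimethoxy-2-methylphenyl)butan-2-ol | COc1cc(OC)c(C)c([C@@H](C)[C@@H](C)O)c1 | intermediate
5 | (3R,4R)-1,6,8-trimethoxy-3,4,5-trimethyl-3,4-dihydro-1H-isochromene (both C-1 epimers) | COC1O[C@H](C)[C@H](C)c2c(C)c(OC)cc(OC)c12 | intermediate
6 | (3R,4R)-3,4,5-trimethyl-3,4-dihydro-1H-isochromene-1,6,8-triol (lactol, both C-1 epimers) | OC1O[C@H](C)[C@H](C)c2c(C)c(O)cc(O)c12 | intermediate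
7 | acetyl chloride | CC(Cl)=O | starting material
8 | acetaldehyde | CC=O | starting material
9 | 2,2,6-trimethyl-4H-1,3-dioxin-4-one | CC1=CC(=O)OC(C)(C)O1 | starting material
10 | ketene | C=C=O | intermediate
11 | (4S)-4-methyloxetan-2-one | C[C@H]1CC(=O)O1 | intermediate
12 | lithium 2,2-dimethyl-6-methylidene-6H-1,3-dioxin-4-olate | [Li]OC1=CC(=C)OC(C)(C)O1 | intermediate
13 | 6-[(4S)-4-hydroxy-2-oxopentyl]-2,2-dimethyl-4H-1,3-dioxin-4-one | C[C@H](O)CC(=O)CC1=CC(=O)OC(C)(C)O1 | intermediate
14 | (7S)-7-hydroxy-3,5-dioxooct-1-en-1-one (acylketene) | C[C@H](O)CC(=O)CC(=O)C=C=O | intermediate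
15 | 4-hydroxy-6-[(2S)-2-hydroxypropyl]-2H-pyran-2-one | C[C@H](O)CC1=CC(O)=CC(=O)O1 | intermediate
16 | 7-hydroxy-5-[(2R,3R)-3-hydroxybutan-2-yl]-3-[(5S)-5-hydroxy-3-oxohexanoyl]-6-methyl-2H-chromen-2-one | Cc1c(O)cc2oc(=O)c(C(=O)CC(=O)C[C@H](C)O)cc2c1[C@@H](C)[C@@H](C)O | intermediate
17 | 7-hydroxy-5-[(2R,3R)-3-hydroxybutan-2-yl]-6-methyl-3-[(2S)-2-methyl-4-oxo-3,4-dihydro-2H-pyran-6-yl]-2H-chromen-2-one | Cc1c(O)cc2oc(=O)c(C3=CC(=O)C[C@H](C)O3)cc2c1[C@@H](C)[C@@H](C)O | target

Total step count: 6. Longest linear sequence: 4 steps (1, 2, 3, 6); the pyrone arm (4, 5) joins at step 6.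

Steps most likely to fail

Step 4. The cycloaddition may lose material to self-condensation of acetaldehyde or dimerisation of ketene, and facial selectivity may be incomplete. In the second stage the ammonium salt may quench too much dienolate, or the dienolate may react through its α-carbon or at the alkyl carbon of the lactone. The fallback buys the stereocentre and uses a harder nucleophile. It sets out from (4S)-4-methyloxetan-2-one 11, purchased as the single enantiomer. The dianion of methyl acetoacetate (NaH, then n-BuLi, THF, 0 → −78 °C) should open 11 at the acyl carbon to methyl (7S)-7-hydroxy-3,5-dioxooctanoate F1. Lactonisation of F1 with DBU in toluene at 80 °C should give pyrone 15, where the route is rejoined.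

Step 6. The pyrone may add to the oxocarbenium or quinone methide form of the lactol and stay as a C-1 adduct without ring opening. The phenol may also attack C-4 of the pyrone and not the lactone carbonyl, or the electrophile may oligomerise. The fallback removes the lactol by masking the side-chain hydroxyl, and sets out from alcohol 4. Acetylation (Ac2O, pyridine, DMAP) should give (2R,3R)-3-(3,5-dimethoxy-2-methylphenyl)butan-2-yl acetate F2. Rieche formylation (Cl2CHOMe, TiCl4, CH2Cl2, −78 → 0 °C) next to the side chain should give (2R,3R)-3-(2-formyl-3,5-dimethoxy-6-methylphenyl)butan-2-yl acetate F3. BBr3 at −78 → 0 °C should give the free salicylaldehyde (2R,3R)-3-(2-formyl-3,5-dihydroxy-6-methylphenyl)butan-2-yl acetate F4. Condensation of F4 with 15 under the conditions of step 6 should give (2R,3R)-3-{7-hydroxy-6-methyl-3-[(2S)-2-methyl-4-oxo-3,4-dihydro-2H-pyran-6-yl]-2-oxo-2H-chromen-5-yl}butan-2-yl acetate F5. Acid-catalysed methanolysis (HCl, MeOH, 40 °C) should then release target 17.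

Step 3. Cleavage of the second aryl methyl ether may be incomplete, the ionised lactol may oligomerise as a quinone methide, and aryl participation at the secondary C–O bond could erode configuration. The fallback demethylates before the ring is built and sets out from alcohol 4. Nucleophilic demethylation (NaSEt, DMF, 150 °C) should give (2R,3R)-3-(3,5-dihydroxy-2-methylphenyl)butan-2-ol F6. Oxa-Pictet–Spengler cyclisation of F6 with HC(OEt)3 and catalytic TsOH, then aqueous work-up, should give lactol 6, where the route is rejoined without passing through 5.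

Further compounds
F1 | step 4 | methyl (7S)-7-hydroxy-3,5-dioxooctanoate | COC(=O)CC(=O)CC(=O)C[C@H](C)O
F2 | step 6 | (2R,3R)-3-(3,5-dimethoxy-2-methylphenyl)butan-2-yl acetate | COc1cc(OC)c(C)c([C@@H](C)[C@@H](C)OC(C)=O)c1
F3 | step 6 | (2R,3R)-3-(2-formyl-3,5-dimethoxy-6-methylphenyl)butan-2-yl acetate | COc1cc(OC)c(C)c([C@@H](C)[C@@H](C)OC(C)=O)c1C=O
F4 | step 6 | (2R,3R)-3-(2-formyl-3,5-dihydroxy-6-methylphenyl)butan-2-yl acetate | Cc1c(O)cc(O)c(C=O)c1[C@@H](C)[C@@H](C)OC(C)=O
F5 | step 6 | (2R,3R)-3-{7-hydroxy-6-methyl-3-[(2S)-2-methyl-4-oxo-3,4-dihydro-2H-pyran-6-yl]-2-oxo-2H-chromen-5-yl}butan-2-yl acetate | Cc1c(O)cc2oc(=O)c(C3=CC(=O)C[C@H](C)O3)cc2c1[C@@H](C)[C@@H](C)OC(C)=O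
F6 | step 3 | (2R,3R)-3-(3,5-dihydroxy-2-methylphenyl)butan-2-ol | Cc1c(O)cc(O)cc1[C@@H](C)[C@@H](C)O
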